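**Plan**

- Retrosynthesis: in both halves at once, cut O1–C8a and C4–C4a (each ring A leaves as an aryne); then trade each C2–O for C2–CHO, rejoin the two CHO groups as a ring CH=CH, and open that cyclohexene by retro-Diels–Alder.
- Forward: a Diels–Alder reaction joins the C2–C3–C3'–C2' chain; ozonolysis/Baeyer–Villiger excises the CH=CH bridge and leaves an oxygen on C2 and C2'; a two-directional double aryne annulation closes both rings C and brings in both rings A; hydrogenolysis ends the route.
- Enabling feature: in each chromanone, O1 and the C4 carbonyl stand on adjacent carbons of ring A (C8a, C4a) and are linked through C2–C3 as a β-oxy carbonyl unit, so a C2 alkoxide and a C4 ester can add across one aryne triple bond.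
- Stereochemistry: all four centres come from the all-cis endo Diels–Alder adduct (meso); Baeyer–Villiger migration and O-arylation retain them, which gives 2,3-trans in each ring C and the meso 3,3' junction.

Key step: step 10

Remark: chromanone numbering (O1, C2, C3, C4, C4a–C8a, primes for the second half) is used for these atoms in all intermediates; the target is the meso (2S,3R,2'R,3'S) isomer, so unsymmetrical intermediates are racemic and are drawn as one enantiomer.

**Route**

Step 1
Reactants: 1 4-(benzyloxy)benzyl chloride; 2 triphenylphosphine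
Product: 3 [4-(benzyloxy)benzyl]triphenylphosphonium chloride
Conditions: PhMe, reflux
Reagents that add atoms: none
Why: SN2 alkylation of the phosphine by the activated benzylic chloride (phosphonium salt formation) should be clean, the salt precipitating from toluene.

Step 2
Reactants: 3 [4-(benzyloxy)benzyl]triphenylphosphonium chloride (2 equiv); 4 glyoxal (40% aqueous)
Product: 6 (1E,3E)-1,4-bis[4-(benzyloxy)phenyl]buta-1,3-diene, via phosphorus ylide 5 (not isolated)
Conditions: LiOEt, EtOH, rt; then I2 (cat.), PhMe, reflux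
Reagents that add atoms: none
Why: double Wittig olefination of both carbonyl groups of glyoxal by the semi-stabilised benzylic ylide, followed by iodine-catalysed equilibration of any Z double bond, should deliver the thermodynamically preferred E,E-diene.

Step 3
Reactants: 6 (1E,3E)-1,4-bis[4-(benzyloxy)phenyl]buta-1,3-diene; 7 maleic anhydride
Product: 8 (3aR,4R,7S,7aS)-4,7-bis[4-(benzyloxy)phenyl]-3a,4,7,7a-tetrahydro-2-benzofuran-1,3-dione (meso; all-cis)
Conditions: xylenes, reflux
Reagents that add atoms: none
Why: thermal Diels–Alder cycloaddition in which suprafacial addition to the E,E-diene places the two aryl groups cis, the cis dienophile keeps the two carbonyl-bearing carbons cis, and the endo transition state puts anhydride and aryl groups on the same face, so all four stereocentres (future C2, C3, C3', C2') are set as the meso all-cis array.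

Step 4
Reactants: 8 the all-cis anhydride
Product: 10 dimethyl (1S,2R,3R,6S)-3,6-bis[4-(benzyloxy)phenyl]cyclohex-4-ene-1,2-dicarboxylate (meso; all-cis), via monoester acid 9 (not isolated)
Conditions: MeOH, DMAP (cat.), CH2Cl2, rt; then TMSCHN2, PhMe/MeOH, 0 °C
Reagents that add atoms: methanol CO; (trimethylsilyl)diazomethane C[Si](C)(C)C=[N+]=[N-]
Why: nucleophilic acyl substitution opens the anhydride and diazoalkane O-methylation esterifies the liberated acid under neutral conditions, which should avoid epimerisation of the cis diester to the trans isomer.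

Step 5
Reactants: 10 the all-cis cyclohexene diester
Product: 12 dimethyl (2R,3S)-2-[(S)-[4-(benzyloxy)phenyl](formyloxy)methyl]-3-[(R)-[4-(benzyloxy)phenyl](formyloxy)methyl]butanedioate (meso), via dialdehyde 11 (not isolated)
Conditions: O3, pyridine, CH2Cl2, −78 °C; cold aq. citric acid wash; then mCPBA, CH2Cl2, 0 °C to rt
Reagents that add atoms: ozone [O-][O+]=O; 3-chloroperoxybenzoic acid OOC(=O)c1cccc(Cl)c1
Why: pyridine-mediated reductive ozonolysis cleaves the only alkene to the dialdehyde, and Baeyer–Villiger oxidation, in which the secondary 4-alkoxybenzylic carbon should migrate in preference to hydrogen and with retention, turns each C2–CHO into C2–OCHO without touching the four stereocentres.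

Step 6
Reactants: 12 the meso bis-formate
Product: 14 dimethyl (2R,3S)-2-[(S)-[4-(benzyloxy)phenyl][(trimethylsilyl)oxy]methyl]-3-[(R)-[4-(benzyloxy)phenyl][(trimethylsilyl)oxy]methyl]butanedioate (meso), via diol diester 13 (not isolated)
Conditions: NH3 (7 M in MeOH), THF, 0 °C; concentrate; then 1-(trimethylsilyl)imidazole, CH2Cl2, 0 °C to rt
Reagents that add atoms: 1-(trimethylsilyl)imidazole C[Si](C)(C)n1ccnc1
Why: ammonolysis removes the very labile formates while the methyl esters persist, and immediate neutral O-silylation masks the γ-hydroxy esters against lactonisation and stores each alkoxide in a fluoride-releasable form.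

Step 7
Reactants: 15 4-(benzyloxy)phenol
Product: 16 4-(benzyloxy)-2-chlorophenol
Conditions: SO2Cl2, i-Bu2NH (cat.), PhMe, rt
Reagents that add atoms: sulfuryl chloride ClS(Cl)(=O)=O
Why: electrophilic aromatic chlorination should occur ortho to the free hydroxyl, the stronger activator, because the para position is blocked.

Step 8
Reactants: 16 4-(benzyloxy)-2-chlorophenol
Product: 17 4-(benzyloxy)-2-bromo-6-chlorophenol
Conditions: NBS, i-Pr2NH (cat.), CH2Cl2, 0 °C
Reagents that add atoms: N-bromosuccinimide BrN1C(=O)CCC1=O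
Why: amine-catalysed electrophilic bromination should take the only remaining position ortho to the hydroxyl.

Step 9
Reactants: 17 4-(benzyloxy)-2-bromo-6-chlorophenol
Product: 20 4-(benzyloxy)-2-chloro-6-(trimethylsilyl)phenyl trifluoromethanesulfonate, via aryl silyl ether 18 (not isolated), via lithium silylphenolate 19 (not isolated)
Conditions: HMDS, THF, 65 °C; concentrate; n-BuLi, THF, −100 °C; then Tf2O, −100 to −78 °C
Reagents that add atoms: hexamethyldisilazane C[Si](C)(C)N[Si](C)(C)C; trifluoromethanesulfonic anhydride FC(F)(F)S(=O)(=O)OS(=O)(=O)C(F)(F)F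
Why: O-silylation, bromine–lithium exchange, retro-Brook 1,3-migration of silicon from oxygen to carbon and triflation of the phenoxide form the standard sequence to ortho-silylaryl triflates, and the chlorine is meta to the lithiated carbon so no aryne can form prematurely.

Step 10
Reactants: 14 the meso bis(silyl ether) diester; 20 4-(benzyloxy)-2-chloro-6-(trimethylsilyl)phenyl trifluoromethanesulfonate (2.5 equiv, added slowly)
Product: 23 (2S,3R,2'R,3'S)-7,7'-bis(benzyloxy)-2,2'-bis[4-(benzyloxy)phenyl]-5,5'-dichloro-[3,3'-bichromane]-4,4'-dione (meso), via aryne 21 (not isolated), via mono-chromanone 22 (not isolated)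
Conditions: CsF, 18-crown-6, THF, rt to 50 °C
Reagents that add atoms: none
Why: Proposed new method: fluoride releases aryne 21 from 20 and the C2/C2' alkoxides from the silyl ethers of 14, each alkoxide adds to the aryne carbon remote from chlorine (O1–C8a) and the ortho aryl carbanion so formed acylates itself on the ester carbonyl three atoms away (C4–C4a) with loss of methoxide, so that the aryne is inserted between O1 and C4 of a β-oxy ester, twice in one flask. The closest known reaction type is the fluoride-mediated annulation of arynes with salicylate esters to xanthones (O-arylation, then intramolecular acylation of the aryl anion), supported by aryne insertion into the N–C(O) bond of β-lactams; new are the aliphatic silyl-masked β-alkoxide and the two-directional use. Each ring C closes by 6-exo-trig attack of the C4a carbanion on the ester carbon after the intermolecular O-arylation. No stereocentre is formed: C2 and C2' keep their configuration because their C–O bonds are not broken, and C3 and C3' because the medium is aprotic and each alkoxide is consumed as it is unveiled, so the configuration of 14 maps onto the 2,3-trans/2',3'-trans meso array of 23. The step needs regioselective O-attack on the unsymmetrical aryne, secured by the chlorine next to the future C4a (aryne distortion, inductive stabilisation of the neighbouring carbanion and the bulk of the secondary alkoxide all point to the remote carbon), and six- over seven-membered acylation, secured by the 1,3-relation of O1 and C4. A γ-lactone formed if an alkoxide first closes on the distal ester is no dead end, since the aryl anion of the other arm opens it and sets that alkoxide free again.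

Step 11
Reactants: 23 the meso tetra-O-benzyl dichloro biflavanone
Product: 24 (2S,3R,2'R,3'S)-7,7'-dihydroxy-2,2'-bis(4-hydroxyphenyl)-[3,3'-bichromane]-4,4'-dione (meso)
Conditions: H2 (1 atm), Pd/C, NaOAc, EtOAc/MeOH, rt
Reagents that add atoms: none
Why: catalytic hydrogenolysis should cleave the four benzyl ethers and, with acetate as HCl scavenger, the two aryl C–Cl bonds activated by the ortho carbonyl, under conditions mild enough to leave ring C and its stereocentres intact.

**Compound list**

1 | 4-(benzyloxy)benzyl chloride | ClCc1ccc(OCc2ccccc2)cc1 | starting material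
2 | triphenylphosphine | c1ccc(cc1)P(c1ccccc1)c1ccccc1 | starting material
3 | [4-(benzyloxy)benzyl]triphenylphosphonium chloride | [Cl-].c1ccc(cc1)[P+](Cc1ccc(OCc2ccccc2)cc1)(c1ccccc1)c1ccccc1 | intermediate
4 | glyoxal (ethanedial) | O=CC=O | starting material
5 | [4-(benzyloxy)benzylidene]triphenylphosphorane (ylide) | c1ccc(cc1)P(=Cc1ccc(OCc2ccccc2)cc1)(c1ccccc1)c1ccccc1 | intermediate
6 | (1E,3E)-1,4-bis[4-(benzyloxy)phenyl]buta-1,3-diene | c1ccc(cc1)COc1ccc(cc1)/C=C/C=C/c1ccc(OCc2ccccc2)cc1 | intermediate
7 | maleic anhydride | O=C1OC(=O)C=C1 | starting material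
8 | (3aR,4R,7S,7aS)-4,7-bis[4-(benzyloxy)phenyl]-3a,4,7,7a-tetrahydro-2-benzofuran-1,3-dione (meso, all-cis) | C1=C[C@@H](c2ccc(OCc3ccccc3)cc2)[C@H]2C(=O)OC(=O)[C@H]2[C@H]1c1ccc(OCc2ccccc2)cc1 | intermediate
9 | rac-all-cis-3,6-bis[4-(benzyloxy)phenyl]-2-(methoxycarbonyl)cyclohex-4-ene-1-carboxylic acid | C1=C[C@@H](c2ccc(OCc3ccccc3)cc2)[C@@H](C(=O)O)[C@@H](C(=O)OC)[C@H]1c1ccc(OCc2ccccc2)cc1 | intermediate
10 | dimethyl (1S,2R,3R,6S)-3,6-bis[4-(benzyloxy)phenyl]cyclohex-4-ene-1,2-dicarboxylate (meso, all-cis) | C1=C[C@@H](c2ccc(OCc3ccccc3)cc2)[C@@H](C(=O)OC)[C@@H](C(=O)OC)[C@H]1c1ccc(OCc2ccccc2)cc1 | intermediate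
11 | dimethyl (2S,3R)-2-[(1S)-1-[4-(benzyloxy)phenyl]-2-oxoethyl]-3-[(1R)-1-[4-(benzyloxy)phenyl]-2-oxoethyl]butanedioate (meso dialdehyde) | O=C[C@@H](c1ccc(OCc2ccccc2)cc1)[C@@H](C(=O)OC)[C@@H](C(=O)OC)[C@H](C=O)c1ccc(OCc2ccccc2)cc1 | intermediate
12 | dimethyl (2R,3S)-2-[(S)-[4-(benzyloxy)phenyl](formyloxy)methyl]-3-[(R)-[4-(benzyloxy)phenyl](formyloxy)methyl]butanedioate (meso) | O=CO[C@@H](c1ccc(OCc2ccccc2)cc1)[C@@H](C(=O)OC)[C@@H](C(=O)OC)[C@H](OC=O)c1ccc(OCc2ccccc2)cc1 | intermediate
13 | dimethyl (2R,3S)-2-[(S)-[4-(benzyloxy)phenyl](hydroxy)methyl]-3-[(R)-[4-(benzyloxy)phenyl](hydroxy)methyl]butanedioate (meso) | O[C@@H](c1ccc(OCc2ccccc2)cc1)[C@@H](C(=O)OC)[C@@H](C(=O)OC)[C@H](O)c1ccc(OCc2ccccc2)cc1 | intermediate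
14 | dimethyl (2R,3S)-2-[(S)-[4-(benzyloxy)phenyl][(trimethylsilyl)oxy]methyl]-3-[(R)-[4-(benzyloxy)phenyl][(trimethylsilyl)oxy]methyl]butanedioate (meso) | C[Si](C)(C)O[C@@H](c1ccc(OCc2ccccc2)cc1)[C@@H](C(=O)OC)[C@@H](C(=O)OC)[C@H](O[Si](C)(C)C)c1ccc(OCc2ccccc2)cc1 | intermediate
15 | 4-(benzyloxy)phenol | Oc1ccc(OCc2ccccc2)cc1 | starting material
16 | 4-(benzyloxy)-2-chlorophenol | Oc1ccc(OCc2ccccc2)cc1Cl | intermediate
17 | 4-(benzyloxy)-2-bromo-6-chlorophenol | Oc1c(Br)cc(OCc2ccccc2)cc1Cl | intermediate
18 | [4-(benzyloxy)-2-bromo-6-chlorophenoxy]trimethylsilane | C[Si](C)(C)Oc1c(Br)cc(OCc2ccccc2)cc1Cl | intermediate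
19 | lithium 4-(benzyloxy)-2-chloro-6-(trimethylsilyl)phenolate | [Li+].[O-]c1c(Cl)cc(OCc2ccccc2)cc1[Si](C)(C)C | intermediate
20 | 4-(benzyloxy)-2-chloro-6-(trimethylsilyl)phenyl trifluoromethanesulfonate | C[Si](C)(C)c1cc(OCc2ccccc2)cc(Cl)c1OS(=O)(=O)C(F)(F)F | intermediate
21 | 5-(benzyloxy)-3-chloro-1,2-didehydrobenzene (aryne) | ClC1=CC(OCc2ccccc2)=CC#C1 | intermediate
22 | rac-methyl (2S,3R)-2-[(2S,3R)-7-(benzyloxy)-2-[4-(benzyloxy)phenyl]-5-chloro-4-oxo-3,4-dihydro-2H-chromen-3-yl]-3-[4-(benzyloxy)phenyl]-3-[(trimethylsilyl)oxy]propanoate | O=C1c2c(Cl)cc(OCc3ccccc3)cc2O[C@H](c2ccc(OCc3ccccc3)cc2)[C@H]1[C@H](C(=O)OC)[C@@H](O[Si](C)(C)C)c1ccc(OCc2ccccc2)cc1 | intermediate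
23 | (2S,3R,2'R,3'S)-7,7'-bis(benzyloxy)-2,2'-bis[4-(benzyloxy)phenyl]-5,5'-dichloro-[3,3'-bichromane]-4,4'-dione (meso) | O=C1c2c(Cl)cc(OCc3ccccc3)cc2O[C@H](c2ccc(OCc3ccccc3)cc2)[C@H]1[C@@H]1C(=O)c2c(Cl)cc(OCc3ccccc3)cc2O[C@H]1c1ccc(OCc2ccccc2)cc1 | intermediate
24 | (2S,3R,2'R,3'S)-7,7'-dihydroxy-2,2'-bis(4-hydroxyphenyl)-[3,3'-bichromane]-4,4'-dione (meso) | O=C1c2ccc(O)cc2O[C@H](c2ccc(O)cc2)[C@H]1[C@@H]1C(=O)c2ccc(O)cc2O[C@H]1c1ccc(O)cc1 | target

**Step count and risks**

Total steps: 11. Longest linear sequence: 8 (steps 1–6, 10, 11); the aryne precursor is a three-step branch (steps 7–9).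

Steps most likely to fail:

1. Step 10 (Proposed new method). What may go wrong: chloride loss or protonation of the ortho-chloro aryl carbanion before it acylates; retro-aldol cleavage of the unveiled β-alkoxide; base-induced epimerisation at C3 by the methoxide set free; addition of the alkoxide to the wrong aryne carbon. Fallback with known chemistry only, in which the two bonds of each ring are made in separate operations: it sets out from 14. Both esters are converted with MeNHOMe·HCl and i-PrMgCl (THF, −20 °C) into the meso bis(N-methoxy-N-methylamide) F1. Addition of 4-(benzyloxy)-2-fluorophenyllithium (from 4-(benzyloxy)-1-bromo-2-fluorobenzene and n-BuLi, −78 °C) forms the C4–C4a bonds and gives the meso bis(2-fluoroaryl ketone) F2. CsF in DMF removes the silyl groups, and each alkoxide displaces the fluoride ortho to its ketone (intramolecular SNAr, O1–C8a, retention at C2) to give the chlorine-free tetra-O-benzyl biflavanone F3. Hydrogenolysis (H2, Pd/C, EtOAc/MeOH) then comes back to the route at 24.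

2. Step 5. What may go wrong: attack of ozone on the electron-rich aryl ether rings in competition with the hindered ring alkene; epimerisation of the α-aryl aldehyde centres before oxidation; migration of hydrogen in place of carbon in the peracid step. Fallback: it sets out from 10. OsO4-catalysed dihydroxylation (NMO, acetone/H2O) on the face opposite to the four substituents gives the meso cis-diol F4. Glycol cleavage with NaIO4 on silica in CH2Cl2 gives the dialdehyde under neutral, pyridine-free conditions, so the fallback comes back to the route at 11, which is oxidised at once with mCPBA as in step 5.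

3. Step 11. What may go wrong: hydrogenolysis of the benzylic C2–O1 bonds of ring C or reduction of the C4 ketones during the slower cleavage of the aryl C–Cl bonds; ring opening of ring C under the buffered conditions with loss of the C3 configuration. Fallback: it sets out from 23. Lewis-acid debenzylation (BCl3, pentamethylbenzene, CH2Cl2, −78 °C) without any hydrogen gives the dichloro tetraphenol F5. A homogeneous transfer hydrodechlorination (Pd(OAc)2, 2-dicyclohexylphosphino-2',4',6'-triisopropylbiphenyl, HCO2Na, DMF, 60 °C) then comes back to the route at 24.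

**Further compounds**

F1 | step 10 | (2R,3S)-2-[(S)-[4-(benzyloxy)phenyl][(trimethylsilyl)oxy]methyl]-3-[(R)-[4-(benzyloxy)phenyl][(trimethylsilyl)oxy]methyl]-N1,N4-dimethoxy-N1,N4-dimethylbutanediamide (meso) | C[Si](C)(C)O[C@@H](c1ccc(OCc2ccccc2)cc1)[C@@H](C(=O)N(C)OC)[C@@H](C(=O)N(C)OC)[C@H](O[Si](C)(C)C)c1ccc(OCc2ccccc2)cc1
F2 | step 10 | (2R,3S)-1,4-bis[4-(benzyloxy)-2-fluorophenyl]-2-[(S)-[4-(benzyloxy)phenyl][(trimethylsilyl)oxy]methyl]-3-[(R)-[4-(benzyloxy)phenyl][(trimethylsilyl)oxy]methyl]butane-1,4-dione (meso) | C[Si](C)(C)O[C@@H](c1ccc(OCc2ccccc2)cc1)[C@@H](C(=O)c1ccc(OCc2ccccc2)cc1F)[C@@H](C(=O)c1ccc(OCc2ccccc2)cc1F)[C@H](O[Si](C)(C)C)c1ccc(OCc2ccccc2)cc1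
F3 | step 10 | (2S,3R,2'R,3'S)-7,7'-bis(benzyloxy)-2,2'-bis[4-(benzyloxy)phenyl]-[3,3'-bichromane]-4,4'-dione (meso) | O=C1c2ccc(OCc3ccccc3)cc2O[C@H](c2ccc(OCc3ccccc3)cc2)[C@H]1[C@@H]1C(=O)c2ccc(OCc3ccccc3)cc2O[C@H]1c1ccc(OCc2ccccc2)cc1
F4 | step 5 | dimethyl 3,6-bis[4-(benzyloxy)phenyl]-4,5-dihydroxycyclohexane-1,2-dicarboxylate, meso, aryl and ester groups all-cis, the two hydroxyls cis to each other and trans to them | O[C@@H]1[C@H](O)[C@@H](c2ccc(OCc3ccccc3)cc2)[C@@H](C(=O)OC)[C@@H](C(=O)OC)[C@H]1c1ccc(OCc2ccccc2)cc1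
F5 | step 11 | (2S,3R,2'R,3'S)-5,5'-dichloro-7,7'-dihydroxy-2,2'-bis(4-hydroxyphenyl)-[3,3'-bichromane]-4,4'-dione (meso) | O=C1c2c(Cl)cc(O)cc2O[C@H](c2ccc(O)cc2)[C@H]1[C@@H]1C(=O)c2c(Cl)cc(O)cc2O[C@H]1c1ccc(O)cc1
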